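A small charge, [free catalyst] = 25 mM against [solid substrate] = 0.50 M, has to carry the solid through solution to target, and the three flasks differ in temperature.

common to all: solid substrate 0.50 M
- autumn: second substrate 0.50 M; free catalyst 12 mM; temperature 70 °C; run made earlier
- summer: second substrate 0.50 M; free catalyst 19 mM; temperature 90 °C; run made earlier
- dawn: second substrate 0.25 M; free catalyst 25 mM; temperature 70 °C; run made earlier
- north-west: second substrate 0.500 M; free catalyst 25 mM; temperature 90 °C; time 15 min
- east: second substrate 0.500 M; free catalyst 25 mM; temperature 75 °C; time 15 min
- north-east: second substrate 0.500 M; free catalyst 25 mM; temperature 105 °C; time 15 min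

| run | time / min | target / % | solid substrate / % |
|---|---|---|---|
| autumn | 2.00 | 1.0 | 90.6 |
| autumn | 4.00 | 1.1 | 83.5 |
| autumn | 10.0 | 4.7 | 67.3 |
| autumn | 25.0 | 16.1 | 41.8 |
| summer | 0.667 | 0 | 94.9 |
| summer | 1.50 | 1.5 | 92.3 |
| summer | 4.00 | 5.6 | 80.7 |
| summer | 10.0 | 22.0 | 57.3 |
| dawn | 2.50 | 1.7 | 89.1 |
| dawn | 8.00 | 8.1 | 69.6 |
| dawn | 15.0 | 19.7 | 51.7 |
| dawn | 25.0 | 37.7 | 28.9 |

(scatter of a reading: 1 percentage point)

- at the start none of the solid substrate is in solution
- what has only dissolved of solid substrate counts as not reacted
- a reading or a percentage of target counts all its forms, free or not

- which flask leads in amount of target, in percent of the solid substrate charged ("all alike" within 1.5 percentage points) (north-west / east / north-east / all alike)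
- how much target is there at the end, in percent of the solid substrate charged: north-west
- how much target is there at the end, in percent of the solid substrate charged: east
- how much target is there at the end, in percent of the solid substrate charged: north-east

Over its last interval, summer gives 0.209 /min as the drain constant: target gained per minute over the mean dissolved pool (what is neither solid nor target), a pseudo-first-order constant that I assume proportional to catalyst and scale to 25 mM. Autumn, scaled likewise, gives 0.0452 /min. The inverse of the drain constant is the lag, as read from these runs 22.1 min at 70 °C and 4.78 min at 90 °C.

I turn the question round: flasks alike within 1.5 percentage points ask for a lag short against 15 min at both these temperatures, so that target follows the solid's loss. The readings show otherwise: the 70 °C lag exceeds the time while the 90 °C lag sits well inside it. Summer's solid leaves at 0.0557 /min, and two steps in series with these constants give me 42.5% for north-west. East, at 75 °C, stands nearer autumn's temperature than summer's, so I expect it well below that, and north-east, hotter than summer, above it.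

The forecast, slightly below my north-west figure, reasons that “The second step is catalyst-driven” and names north-east, with 41% (35% to 47%) in north-west, 20% (16% to 24%) in east and 57% (43% to 67%) in north-east.

The simulation puts north-east ahead: 63.6% there, 44.9% in north-west, 23.2% in east.

    catalyst intermediate A → free catalyst + target (k = 0.180 /s, Ea = 101 kJ/mol)
    starting material + free catalyst ⇌ catalyst intermediate A (K = 320 /M, k = 0.260 /M/s, Ea = 54.0 kJ/mol, ΔH = −58.0 kJ/mol)
    starting material ⇌ dormant form (K = 0.600, k = 0.00400 /s, Ea = 101 kJ/mol, ΔH = −14.0 kJ/mol)
    second substrate + free catalyst ⇌ catalyst intermediate B (K = 1.10 /M, k = 0.270 /M/s, Ea = 68.0 kJ/mol, ΔH = −44.0 kJ/mol)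
    solid substrate ⇌ starting material, rate k5*(cs5 - [starting material]) while solid is left; crystals form when [starting material] > cs5 (solubility = 0.180 M, k = 0.00270 /s)
    crystals ⇌ target, rate k6*(cs6 - [target]) while solid is left; crystals form when [target] > cs6 (solubility = 0.180 M, k = 0.550 /s)
    catalyst intermediate B → free catalyst + second product (k = 0.110 /s, Ea = 83.0 kJ/mol)
    (constants at 90 °C)

Reckoned the same way from its states between 7.50 min and 15.0 min, east has a drain constant of 0.0792 /min, above autumn's scaled 0.0452 /min and below summer's scaled 0.209 /min. A neighbour flask, east with its free catalyst cut to 0.0063 M, a quarter of east's charge, should by my proportionality assumption have a drain constant of 0.0200 /min and a lag of 50.1 min. Scaling east's target by that same factor gives 5.85%, and that neighbour flask holds 6.51% of target.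

The data come from a simulation from invented constants, noise included.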